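**Strategy** (labdane numbering, C1 to C20)

- Cuts, in retrosynthetic order: the C19–O bond of the tiglate; C4–C5 and C9–C10 together with C8=C17 (one oxidative radical bicyclisation of an open-chain trienyl α-methyl β-keto ester carrying a temporary C3 ketone); C1–C2 (keto ester dianion plus allylic bromide); C6–C7 (allyl sulfone anion plus allylic bromide).
- Forward: a C10 bromide from (R)-linalool and a C5 sulfone from prenyl bromide are joined (C6–C7); the C15 bromide is joined to the 2-methylacetoacetate (C1–C2); ring A and then ring B close in the single key step; the C3 oxygen is removed, the ester is reduced to the C19 alcohol and the tiglate goes on last.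
- Feature that allows the key step: C4 is quaternary and its axial carbon C19 sits at a level an ester can deliver, while ring B ends in the exocyclic C8=C17 alkene beside tertiary C9. C4 can therefore start the cascade as a 1,3-dicarbonyl radical (C19 ester, C3 ketone) and C8 can end it as a tertiary radical that divalent copper oxidises to the methylene.
- Stereochemistry: C13 is carried over from (R)-linalool; C4, C5, C9 and C10 arise together in the key step (chair-chair transition state of the E,E-triene for the relative configuration, the (1R,2S,5R)-8-phenylmenthyl ester for the absolute one); the E tiglate comes with tiglic acid.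

Key step: step 13

Assumption: the free α-methyl dicarbonyl radical is taken to react with its C3 carbonyl syn to the α-methyl and its ester carbonyl s-cis to C3 (alkoxy group turned away from C2); in that rotamer the (1R,2S,5R)-8-phenylmenthyl group covers the Si face of C4, and Re-face attack with an axial ester gives the 10β-methyl (normal labdane) series, so this enantiomer of the auxiliary is used.

**Route**

Step 1
Reactants: 1 (R)-(−)-linalool
Product: 2 (3R)-3-(tert-butyldimethylsilyloxy)-3,7-dimethylocta-1,6-diene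
Conditions: TBSOTf, 2,6-lutidine, CH2Cl2, 0 °C to rt
Reagents that add atoms: tert-butyldimethylsilyl triflate, CC(C)(C)[Si](C)(C)OS(=O)(=O)C(F)(F)F
Why: O-silylation of a hindered tertiary alcohol with the silyl triflate and a non-nucleophilic base is routine and does not touch the C3 centre.

Step 2
Reactants: 2 (3R)-3-(tert-butyldimethylsilyloxy)-3,7-dimethylocta-1,6-diene
Product: 3 (2E,6R)-6-(tert-butyldimethylsilyloxy)-2,6-dimethylocta-2,7-dien-1-ol
Conditions: SeO2 (0.3 equiv), t-BuOOH (2.5 equiv), salicylic acid (0.1 equiv), CH2Cl2, rt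
Reagents that add atoms: tert-butyl hydroperoxide, CC(C)(C)OO (oxygen relayed through catalytic selenium dioxide, O=[Se]=O)
Why: Sharpless-type SeO2 allylic oxidation (ene reaction, then [2,3]-sigmatropic shift) attacks the electron-rich trisubstituted alkene at its E methyl group and ignores the vinyl group, which has no allylic hydrogen, so the E allylic alcohol should result.

Step 3
Reactants: 3 (2E,6R)-6-(tert-butyldimethylsilyloxy)-2,6-dimethylocta-2,7-dien-1-ol
Product: 4 (3R,6E)-8-bromo-3-(tert-butyldimethylsilyloxy)-3,7-dimethylocta-1,6-diene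
Conditions: CBr4, PPh3, CH2Cl2, −20 to 0 °C
Reagents that add atoms: carbon tetrabromide, BrC(Br)(Br)Br
Why: Appel bromination converts a primary allylic alcohol to the bromide under neutral conditions, without allylic transposition and without loss of the tertiary silyl ether.

Step 4
Reactants: 5 prenyl bromide (1-bromo-3-methylbut-2-ene)
Product: 6 prenyl phenyl sulfone [(3-methylbut-2-enyl)sulfonylbenzene]
Conditions: PhSO2Na, DMF, rt
Reagents that add atoms: sodium benzenesulfinate, [Na+].[O-]S(=O)c1ccccc1
Why: SN2 S-alkylation of the sulfinate by a primary allylic bromide gives the sulfone directly.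

Step 5
Reactants: 6 prenyl phenyl sulfone
Product: 7 (E)-2-methyl-4-(phenylsulfonyl)but-2-en-1-ol
Conditions: SeO2 (0.5 equiv), t-BuOOH (3 equiv), CH2Cl2, rt
Reagents that add atoms: tert-butyl hydroperoxide, CC(C)(C)OO (oxygen relayed through catalytic selenium dioxide, O=[Se]=O)
Why: the same SeO2 allylic oxidation hydroxylates the E methyl group, the sulfonyl-bearing CH2 being deactivated, which fixes the E geometry of the later C5=C10 alkene.

Step 6
Reactants: 7 (E)-2-methyl-4-(phenylsulfonyl)but-2-en-1-ol
Product: 8 (E)-tert-butyldimethyl[2-methyl-4-(phenylsulfonyl)but-2-enyloxy]silane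
Conditions: TBSCl, imidazole, DMF, rt
Reagents that add atoms: tert-butyldimethylsilyl chloride, CC(C)(C)[Si](C)(C)Cl
Why: standard O-silylation of a primary alcohol, which masks the hydroxyl for the carbanion step.

Step 7
Reactants: 8 (E)-tert-butyldimethyl[2-methyl-4-(phenylsulfonyl)but-2-enyloxy]silane; 4 (3R,6E)-8-bromo-3-(tert-butyldimethylsilyloxy)-3,7-dimethylocta-1,6-diene
Product: 9 (3R,6E,10E)-3,12-bis(tert-butyldimethylsilyloxy)-3,7,11-trimethyl-9-(phenylsulfonyl)dodeca-1,6,10-triene (both C9 epimers)
Conditions: n-BuLi, THF, −78 °C; then 4, −78 to −20 °C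
Reagents that add atoms: none
Why: alkylation of the α-sulfonyl allyl anion at its α-carbon by a primary allylic bromide (sulfone alkylation, SN2) forms C6–C7 with both E alkenes kept; the new sulfonyl-bearing centre is a mixture that the next step removes.

Step 8
Reactants: 9 (3R,6E,10E)-3,12-bis(tert-butyldimethylsilyloxy)-3,7,11-trimethyl-9-(phenylsulfonyl)dodeca-1,6,10-triene
Product: 10 (3R,6E,10E)-3,12-bis(tert-butyldimethylsilyloxy)-3,7,11-trimethyldodeca-1,6,10-triene
Conditions: PdCl2(dppp) (5 mol %), LiBHEt3, THF, 0 °C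
Reagents that add atoms: none
Why: palladium-catalysed hydride desulfonylation of an allylic sulfone: zerovalent palladium ionises the C–S bond and hydride goes to the less substituted end of the π-allyl, so the trisubstituted E alkene stays in place, while silyl ethers are not ionised.

Step 9
Reactants: 10 (3R,6E,10E)-3,12-bis(tert-butyldimethylsilyloxy)-3,7,11-trimethyldodeca-1,6,10-triene
Product: 11 (2E,6E,10R)-10-(tert-butyldimethylsilyloxy)-2,6,10-trimethyldodeca-2,6,11-trien-1-ol
Conditions: HF·pyridine, pyridine, THF, 0 °C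
Reagents that add atoms: none
Why: selective desilylation on steric grounds, since buffered HF·pyridine cleaves an unhindered primary silyl ether far faster than a tertiary one and is not acidic enough to ionise the tertiary allylic ether.

Step 10
Reactants: 11 (2E,6E,10R)-10-(tert-butyldimethylsilyloxy)-2,6,10-trimethyldodeca-2,6,11-trien-1-ol
Product: 12 (3R,6E,10E)-12-bromo-3-(tert-butyldimethylsilyloxy)-3,7,11-trimethyldodeca-1,6,10-triene
Conditions: CBr4, PPh3, CH2Cl2, −20 to 0 °C
Reagents that add atoms: carbon tetrabromide, BrC(Br)(Br)Br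
Why: Appel bromination of the primary allylic alcohol, as in step 3, with the alkene geometry retained.

Step 11
Reactants: 13 ethyl 2-methylacetoacetate; 14 (1R,2S,5R)-(−)-8-phenylmenthol
Product: 15 (1R,2S,5R)-8-phenylmenthyl 2-methyl-3-oxobutanoate (both C2 epimers)
Conditions: DMAP (0.2 equiv), toluene, reflux, EtOH distilled off
Reagents that add atoms: none
Why: DMAP-catalysed transesterification of a β-keto ester, which runs through the acyl ketene and is driven by removal of ethanol; the carbinol centre of the auxiliary is not involved.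

Step 12
Reactants: 15 (1R,2S,5R)-8-phenylmenthyl 2-methyl-3-oxobutanoate; 12 (3R,6E,10E)-12-bromo-3-(tert-butyldimethylsilyloxy)-3,7,11-trimethyldodeca-1,6,10-triene
Product: 16 (1R,2S,5R)-8-phenylmenthyl (6E,10E,14R)-14-(tert-butyldimethylsilyloxy)-2,6,10,14-tetramethyl-3-oxohexadeca-6,10,15-trienoate (both C2 epimers)
Conditions: NaH, THF, 0 °C; n-BuLi, 0 °C; then 12, 0 °C to rt; H2O
Reagents that add atoms: none
Why: Weiler dianion alkylation, in which the more basic terminal carbanion of the keto ester dianion attacks the primary allylic bromide (SN2) and forms C1–C2; the epimeric α-centre is erased in the next step.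

Step 13
Reactants: 16 (1R,2S,5R)-8-phenylmenthyl (6E,10E,14R)-14-(tert-butyldimethylsilyloxy)-2,6,10,14-tetramethyl-3-oxohexadeca-6,10,15-trienoate
Product: 17 (1R,2S,5R)-8-phenylmenthyl (13R)-13-(tert-butyldimethylsilyloxy)-3-oxolabda-8(17),14-dien-19-oate (4β-ester, 4α-CH3, 5α-H, 9α-H, 10β-CH3)
Conditions: Mn(OAc)3·2H2O (2.2 equiv), Cu(OAc)2·H2O (1.0 equiv), degassed AcOH, 25 °C
Reagents that add atoms: none
Why: Mn(OAc)3 oxidises the keto ester enol to the electrophilic C4 radical, which adds to C5 of the C5=C10 alkene; the tertiary C10 radical adds to C9 of the C8=C9 alkene, and Cu(OAc)2 turns the tertiary C8 radical into an alkylcopper species that loses a C17 hydrogen to give the C8=C17 methylene, Mn(OAc)3 returning copper to the divalent state. This is the known oxidative free-radical polyene cyclisation of α-methyl β-keto esters with trivalent manganese and divalent copper, including its 8-phenylmenthyl ester-directed form, applied here to a chain with a silylated linalyl tail. Ring A closes 6-endo-trig (C4–C5) and ring B closes 6-endo-trig (C9–C10), in that order. C5, C10 and C9 are fixed by the chair-chair transition state of the two E alkenes (trans fusion, 10β-methyl, equatorial C11 chain), and C4 relative to them by the radical geometry, in which the C3 carbonyl lies syn to the α-methyl so that C2 is syn to the ester and the ester finishes axial, cis to C20. The absolute sense is set by the auxiliary, whose phenyl ring covers the Si face of C4 in the rotamer with the ester carbonyl s-cis to C3, so that the alkene adds to the Re face and the normal labdane series results. The step needs this face selectivity, copper capture of the C8 radical ahead of its 6-exo or 7-endo attack on the C14=C15 vinyl group, and loss of a methyl rather than a ring hydrogen; these rest on the aryl shielding, on a full equivalent of Cu(OAc)2 against a slow addition to a monosubstituted alkene beside a quaternary carbon, and on the usual preference of the copper elimination for the least hindered β-hydrogen, while the α-methyl group leaves a quaternary C4 that cannot be oxidised again.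

Step 14
Reactants: 17 (1R,2S,5R)-8-phenylmenthyl (13R)-13-(tert-butyldimethylsilyloxy)-3-oxolabda-8(17),14-dien-19-oate
Product: 18 (1R,2S,5R)-8-phenylmenthyl (13R)-13-(tert-butyldimethylsilyloxy)-3-hydroxylabda-8(17),14-dien-19-oate (C3 epimers, 3β-alcohol expected to prevail)
Conditions: NaBH4, MeOH/THF, 0 °C
Reagents that add atoms: none
Why: chemoselective borohydride reduction of the ketone beside the hindered ester; the C3 configuration does not matter because the oxygen is removed.

Step 15
Reactants: 18 (1R,2S,5R)-8-phenylmenthyl (13R)-13-(tert-butyldimethylsilyloxy)-3-hydroxylabda-8(17),14-dien-19-oate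
Product: 19 (1R,2S,5R)-8-phenylmenthyl (13R)-13-(tert-butyldimethylsilyloxy)-3-(imidazol-1-ylthiocarbonyloxy)labda-8(17),14-dien-19-oate
Conditions: 1,1'-thiocarbonyldiimidazole, DMAP, ClCH2CH2Cl, 80 °C
Reagents that add atoms: 1,1'-thiocarbonyldiimidazole, S=C(n1ccnc1)n1ccnc1
Why: thioacylation of the secondary alcohol to the Barton–McCombie precursor under neutral conditions, which avoids an alkoxide that could open the β-hydroxy ester by retro-aldol cleavage.

Step 16
Reactants: 19 (1R,2S,5R)-8-phenylmenthyl (13R)-13-(tert-butyldimethylsilyloxy)-3-(imidazol-1-ylthiocarbonyloxy)labda-8(17),14-dien-19-oate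
Product: 20 (1R,2S,5R)-8-phenylmenthyl (13R)-13-(tert-butyldimethylsilyloxy)labda-8(17),14-dien-19-oate
Conditions: Bu3SnH, AIBN (cat.), toluene, 100 °C
Reagents that add atoms: none
Why: Barton–McCombie radical deoxygenation; the secondary C3 radical has no alkene within cyclisation range and no stereocentre of the product is touched.

Step 17
Reactants: 20 (1R,2S,5R)-8-phenylmenthyl (13R)-13-(tert-butyldimethylsilyloxy)labda-8(17),14-dien-19-oate
Product: 21 (13R)-13-(tert-butyldimethylsilyloxy)labda-8(17),14-dien-19-ol (4β-CH2OH, 5α-H, 9α-H, 10β-CH3)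
Conditions: LiAlH4, THF, reflux; aqueous work-up
Reagents that add atoms: none
Why: hydride reduction of the ester to the primary alcohol, chosen because a neopentyl axial ester of this kind resists hydrolysis; the auxiliary is returned as the alcohol, and the tertiary silyl ether and the alkenes are inert.

Step 18
Reactants: 21 (13R)-13-(tert-butyldimethylsilyloxy)labda-8(17),14-dien-19-ol; 22 tiglic acid [(E)-2-methylbut-2-enoic acid]
Product: 24 (13R)-13-(tert-butyldimethylsilyloxy)labda-8(17),14-dien-19-yl (E)-2-methylbut-2-enoate, via tiglic 2,4,6-trichlorobenzoic anhydride 23 (not isolated)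
Conditions: 2,4,6-trichlorobenzoyl chloride, Et3N, toluene, rt; then 21, DMAP, toluene, 60 °C
Reagents that add atoms: none
Why: Yamaguchi esterification, in which DMAP opens the mixed anhydride at the unhindered tigloyl carbonyl and the acylpyridinium acylates the neopentyl alcohol; the E alkene is the stable isomer and is kept.

Step 19
Reactants: 24 (13R)-13-(tert-butyldimethylsilyloxy)labda-8(17),14-dien-19-yl (E)-2-methylbut-2-enoate
Product: 25 (13R)-13-hydroxylabda-8(17),14-dien-19-yl (E)-2-methylbut-2-enoate, (4S,5R,9S,10R,13R), CNP0313179.1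
Conditions: TBAF, THF, 50 °C
Reagents that add atoms: none
Why: fluoride desilylation of the tertiary silyl ether, which needs warming, while the hindered neopentyl tiglate should resist fluoride and the C13–O bond is never broken.

**Compound list**

1 | (R)-(−)-linalool | C=C[C@](C)(O)CCC=C(C)C | starting material
2 | (3R)-3-(tert-butyldimethylsilyloxy)-3,7-dimethylocta-1,6-diene | C=C[C@](C)(O[Si](C)(C)C(C)(C)C)CCC=C(C)C | intermediate
3 | (2E,6R)-6-(tert-butyldimethylsilyloxy)-2,6-dimethylocta-2,7-dien-1-ol | C=C[C@](C)(O[Si](C)(C)C(C)(C)C)CC/C=C(\C)CO | intermediate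
4 | (3R,6E)-8-bromo-3-(tert-butyldimethylsilyloxy)-3,7-dimethylocta-1,6-diene | C=C[C@](C)(O[Si](C)(C)C(C)(C)C)CC/C=C(\C)CBr | intermediate
5 | prenyl bromide | CC(C)=CCBr | starting material
6 | prenyl phenyl sulfone | CC(C)=CCS(=O)(=O)c1ccccc1 | intermediate
7 | (E)-2-methyl-4-(phenylsulfonyl)but-2-en-1-ol | O=S(=O)(C/C=C(\C)CO)c1ccccc1 | intermediate
8 | (E)-tert-butyldimethyl[2-methyl-4-(phenylsulfonyl)but-2-enyloxy]silane | O=S(=O)(C/C=C(\C)CO[Si](C)(C)C(C)(C)C)c1ccccc1 | intermediate
9 | (3R,6E,10E)-3,12-bis(tert-butyldimethylsilyloxy)-3,7,11-trimethyl-9-(phenylsulfonyl)dodeca-1,6,10-triene, C9 epimers | C=C[C@](C)(O[Si](C)(C)C(C)(C)C)CC/C=C(\C)CC(/C=C(\C)CO[Si](C)(C)C(C)(C)C)S(=O)(=O)c1ccccc1 | intermediate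
10 | (3R,6E,10E)-3,12-bis(tert-butyldimethylsilyloxy)-3,7,11-trimethyldodeca-1,6,10-triene | C=C[C@](C)(O[Si](C)(C)C(C)(C)C)CC/C=C(\C)CC/C=C(\C)CO[Si](C)(C)C(C)(C)C | intermediate
11 | (2E,6E,10R)-10-(tert-butyldimethylsilyloxy)-2,6,10-trimethyldodeca-2,6,11-trien-1-ol | C=C[C@](C)(O[Si](C)(C)C(C)(C)C)CC/C=C(\C)CC/C=C(\C)CO | intermediate
12 | (3R,6E,10E)-12-bromo-3-(tert-butyldimethylsilyloxy)-3,7,11-trimethyldodeca-1,6,10-triene | C=C[C@](C)(O[Si](C)(C)C(C)(C)C)CC/C=C(\C)CC/C=C(\C)CBr | intermediate
13 | ethyl 2-methylacetoacetate | CCOC(=O)C(C)C(C)=O | starting material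
14 | (1R,2S,5R)-(−)-8-phenylmenthol | O[C@@H]1C[C@H](C)CC[C@H]1C(C)(C)c1ccccc1 | starting material
15 | (1R,2S,5R)-8-phenylmenthyl 2-methyl-3-oxobutanoate, C2 epimers | CC(=O)C(C)C(=O)O[C@@H]1C[C@H](C)CC[C@H]1C(C)(C)c1ccccc1 | intermediate
16 | (1R,2S,5R)-8-phenylmenthyl (6E,10E,14R)-14-(tert-butyldimethylsilyloxy)-2,6,10,14-tetramethyl-3-oxohexadeca-6,10,15-trienoate, C2 epimers | C=C[C@](C)(O[Si](C)(C)C(C)(C)C)CC/C=C(\C)CC/C=C(\C)CCC(=O)C(C)C(=O)O[C@@H]1C[C@H](C)CC[C@H]1C(C)(C)c1ccccc1 | intermediate
17 | (1R,2S,5R)-8-phenylmenthyl (13R)-13-(tert-butyldimethylsilyloxy)-3-oxolabda-8(17),14-dien-19-oate | C=C[C@](C)(O[Si](C)(C)C(C)(C)C)CC[C@H]1C(=C)CC[C@H]2[C@@](C)(C(=O)O[C@@H]3C[C@H](C)CC[C@H]3C(C)(C)c3ccccc3)C(=O)CC[C@]12C | intermediate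
18 | (1R,2S,5R)-8-phenylmenthyl (13R)-13-(tert-butyldimethylsilyloxy)-3-hydroxylabda-8(17),14-dien-19-oate, C3 epimers | C=C[C@](C)(O[Si](C)(C)C(C)(C)C)CC[C@H]1C(=C)CC[C@H]2[C@@](C)(C(=O)O[C@@H]3C[C@H](C)CC[C@H]3C(C)(C)c3ccccc3)C(O)CC[C@]12C | intermediate
19 | (1R,2S,5R)-8-phenylmenthyl (13R)-13-(tert-butyldimethylsilyloxy)-3-(imidazol-1-ylthiocarbonyloxy)labda-8(17),14-dien-19-oate, C3 epimers | C=C[C@](C)(O[Si](C)(C)C(C)(C)C)CC[C@H]1C(=C)CC[C@H]2[C@@](C)(C(=O)O[C@@H]3C[C@H](C)CC[C@H]3C(C)(C)c3ccccc3)C(OC(=S)n3ccnc3)CC[C@]12C | intermediate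
20 | (1R,2S,5R)-8-phenylmenthyl (13R)-13-(tert-butyldimethylsilyloxy)labda-8(17),14-dien-19-oate | C=C[C@](C)(O[Si](C)(C)C(C)(C)C)CC[C@H]1C(=C)CC[C@H]2[C@@](C)(C(=O)O[C@@H]3C[C@H](C)CC[C@H]3C(C)(C)c3ccccc3)CCC[C@]12C | intermediate
21 | (13R)-13-(tert-butyldimethylsilyloxy)labda-8(17),14-dien-19-ol | C=C[C@](C)(O[Si](C)(C)C(C)(C)C)CC[C@H]1C(=C)CC[C@H]2[C@@](C)(CO)CCC[C@]12C | intermediate
22 | tiglic acid | C/C=C(\C)C(=O)O | starting material
23 | tiglic 2,4,6-trichlorobenzoic anhydride, formed in the flask and not isolated | C/C=C(\C)C(=O)OC(=O)c1c(Cl)cc(Cl)cc1Cl | intermediate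
24 | (13R)-13-(tert-butyldimethylsilyloxy)labda-8(17),14-dien-19-yl (E)-2-methylbut-2-enoate | C=C[C@](C)(O[Si](C)(C)C(C)(C)C)CC[C@H]1C(=C)CC[C@H]2[C@@](C)(COC(=O)/C(C)=C/C)CCC[C@]12C | intermediate
25 | (4S,5R,9S,10R,13R)-13-hydroxylabda-8(17),14-dien-19-yl (E)-2-methylbut-2-enoate, CNP0313179.1 | C=C[C@](C)(O)CC[C@H]1C(=C)CC[C@H]2[C@@](C)(COC(=O)/C(C)=C/C)CCC[C@]12C | target

**Count**

Total step count: 19.
Longest linear sequence: 15 steps, from (R)-linalool (steps 1, 2, 3, 7, 8, 9, 10, 12, 13, 14, 15, 16, 17, 18, 19).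

**Steps most likely to fail**

Step 13. The two faces of the C4 radical may be told apart poorly, or in the opposite sense, because no metal chelate fixes the ester rotamer of a free α-methyl radical; endocyclic elimination can also erode the yield. The fallback moves the making of the quaternary centre out of the radical step. It sets out from bromide 12. Alkylation of 12 with the dianion (NaH, then n-BuLi) of (1S,2R,5S)-8-phenylmenthyl acetoacetate F1 (prepared from commercial (1S,2R,5S)-8-phenylmenthol and 2,2,6-trimethyl-4H-1,3-dioxin-4-one in hot xylene) should give the α-unsubstituted trienyl keto ester F2. Cyclisation of F2 with Mn(OAc)3·2H2O and Cu(OAc)2·H2O in CF3CH2OH at 0 °C in the presence of Yb(OTf)3 is the variant in which 8-phenylmenthyl control of an α-unsubstituted keto ester is established. There the chelated enolate places the ester equatorial, so the antipodal auxiliary leads to the same 10β-methyl series and should give the bicyclic keto ester F3. C-Methylation of F3 (K2CO3, MeI, acetone) from the α face, anti to the axial C20 methyl, should give the 4α-methyl 4β-ester F4. The operations of steps 14 to 17 then follow: NaBH4 to the hydroxy ester F5, thiocarbonyldiimidazole to the thiocarbonyl derivative F6, Bu3SnH to the deoxygenated ester F7, and LiAlH4. The fallback comes back to the route at alcohol 21.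

Step 17. Hydride addition may stall at the axial C19 carbonyl, which is crowded by the quaternary C4, the C20 methyl and the bulky alkoxy group, and forcing it may start to strip the silyl ether. The fallback reduces the ester earlier, with help from the neighbouring oxygen, and sets out from keto ester 17. LiAlH4 in THF at 0 °C to rt reduces the ketone first, and the C3 alkoxyaluminium hydride can deliver hydride to the adjacent ester from within, giving (13R)-13-(tert-butyldimethylsilyloxy)labda-8(17),14-diene-3,19-diol F8 and the auxiliary. Yamaguchi acylation with tiglic acid 22 (through 23) at 0 °C to rt should take the primary C19 hydroxyl in preference to the secondary C3 hydroxyl beside the quaternary centre, giving the 3-hydroxy 19-tiglate F9. Thiocarbonyldiimidazole then gives the imidazolylthiocarbonate F10, and Bu3SnH with AIBN removes the C3 oxygen. The fallback comes back to the route at silyl ether 24.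

Step 19. Fluoride attack at the hindered tertiary silyl ether may be so slow that cleavage of the tiglate by fluoride or adventitious hydroxide, or ionisation of the tertiary allylic C13–O bond, overtakes it. The fallback changes the order of events and sets out from alcohol 21. Desilylation with TBAF in THF at reflux, with no ester yet present, should give (13R)-labda-8(17),14-diene-13,19-diol F11. Yamaguchi acylation of F11 with tiglic acid 22 (through 23) then esterifies only the primary C19 hydroxyl, the tertiary C13 hydroxyl being inert. The fallback comes back to the route at the target 25.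

**Further compounds**

F1 | step 13 | (1S,2R,5S)-8-phenylmenthyl acetoacetate | CC(=O)CC(=O)O[C@H]1C[C@@H](C)CC[C@@H]1C(C)(C)c1ccccc1
F2 | step 13 | (1S,2R,5S)-8-phenylmenthyl (6E,10E,14R)-14-(tert-butyldimethylsilyloxy)-6,10,14-trimethyl-3-oxohexadeca-6,10,15-trienoate | C=C[C@](C)(O[Si](C)(C)C(C)(C)C)CC/C=C(\C)CC/C=C(\C)CCC(=O)CC(=O)O[C@H]1C[C@@H](C)CC[C@@H]1C(C)(C)c1ccccc1
F3 | step 13 | (1S,2R,5S)-8-phenylmenthyl (13R)-13-(tert-butyldimethylsilyloxy)-3-oxo-18-norlabda-8(17),14-dien-19-oate (C4 enolisable) | C=C[C@](C)(O[Si](C)(C)C(C)(C)C)CC[C@H]1C(=C)CC[C@H]2C(C(=O)O[C@H]3C[C@@H](C)CC[C@@H]3C(C)(C)c3ccccc3)C(=O)CC[C@]12C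
F4 | step 13 | (1S,2R,5S)-8-phenylmenthyl (13R)-13-(tert-butyldimethylsilyloxy)-3-oxolabda-8(17),14-dien-19-oate | C=C[C@](C)(O[Si](C)(C)C(C)(C)C)CC[C@H]1C(=C)CC[C@H]2[C@@](C)(C(=O)O[C@H]3C[C@@H](C)CC[C@@H]3C(C)(C)c3ccccc3)C(=O)CC[C@]12C
F5 | step 13 | (1S,2R,5S)-8-phenylmenthyl (13R)-13-(tert-butyldimethylsilyloxy)-3-hydroxylabda-8(17),14-dien-19-oate, C3 epimers | C=C[C@](C)(O[Si](C)(C)C(C)(C)C)CC[C@H]1C(=C)CC[C@H]2[C@@](C)(C(=O)O[C@H]3C[C@@H](C)CC[C@@H]3C(C)(C)c3ccccc3)C(O)CC[C@]12C
F6 | step 13 | (1S,2R,5S)-8-phenylmenthyl (13R)-13-(tert-butyldimethylsilyloxy)-3-(imidazol-1-ylthiocarbonyloxy)labda-8(17),14-dien-19-oate, C3 epimers | C=C[C@](C)(O[Si](C)(C)C(C)(C)C)CC[C@H]1C(=C)CC[C@H]2[C@@](C)(C(=O)O[C@H]3C[C@@H](C)CC[C@@H]3C(C)(C)c3ccccc3)C(OC(=S)n3ccnc3)CC[C@]12C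
F7 | step 13 | (1S,2R,5S)-8-phenylmenthyl (13R)-13-(tert-butyldimethylsilyloxy)labda-8(17),14-dien-19-oate | C=C[C@](C)(O[Si](C)(C)C(C)(C)C)CC[C@H]1C(=C)CC[C@H]2[C@@](C)(C(=O)O[C@H]3C[C@@H](C)CC[C@@H]3C(C)(C)c3ccccc3)CCC[C@]12C
F8 | step 17 | (13R)-13-(tert-butyldimethylsilyloxy)labda-8(17),14-diene-3,19-diol, C3 epimers | C=C[C@](C)(O[Si](C)(C)C(C)(C)C)CC[C@H]1C(=C)CC[C@H]2[C@@](C)(CO)C(O)CC[C@]12C
F9 | step 17 | (13R)-13-(tert-butyldimethylsilyloxy)-3-hydroxylabda-8(17),14-dien-19-yl (E)-2-methylbut-2-enoate, C3 epimers | C=C[C@](C)(O[Si](C)(C)C(C)(C)C)CC[C@H]1C(=C)CC[C@H]2[C@@](C)(COC(=O)/C(C)=C/C)C(O)CC[C@]12C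
F10 | step 17 | (13R)-13-(tert-butyldimethylsilyloxy)-3-(imidazol-1-ylthiocarbonyloxy)labda-8(17),14-dien-19-yl (E)-2-methylbut-2-enoate, C3 epimers | C=C[C@](C)(O[Si](C)(C)C(C)(C)C)CC[C@H]1C(=C)CC[C@H]2[C@@](C)(COC(=O)/C(C)=C/C)C(OC(=S)n3ccnc3)CC[C@]12C
F11 | step 19 | (13R)-labda-8(17),14-diene-13,19-diol | C=C[C@](C)(O)CC[C@H]1C(=C)CC[C@H]2[C@@](C)(CO)CCC[C@]12C
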